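**Retrosynthetic overview**
- The target comes from acetylation of its C4 alcohol, the only free hydroxyl at that stage.
- The oxirane (C6–O bond, second ring, C6 quaternary centre) comes from anodic, iodide-mediated dehydrogenative closure of the C5-hydroxy ketone that carries H and farnesyl at C6.
- The C6–C1′ bond comes from alkylating the oxido-dienolate of (4R,5S)-4,5-dihydroxy-3-methylcyclohex-2-enone with (E,E)-farnesyl bromide.
- That enone comes from HAT oxygenation (H to C6, O to C1) of the diene in toluene cis-dihydrodiol, which supplies the carbocycle, the methyl group, C4 and C5.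
- Ring order: the six-membered ring is bought, and the oxirane is closed in the last-but-one step. No protecting groups are used.

Assumption: (1S,2R)-3-methylcyclohexa-3,5-diene-1,2-diol (whole-cell fermentation product of toluene, sold as a catalogue chiral building block) is taken as a purchasable starting material.

Ring numbering in the comments follows the target: C1 = C=O, C2 = CH, C3 = C–CH3, C4 = CH–O, C5 = oxirane CH, C6 = oxirane C bearing farnesyl.

**Step 1**
Reactants: 1 (1S,2R)-3-methylcyclohexa-3,5-diene-1,2-diol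
Product: 3 (4R,5S)-4,5-dihydroxy-3-methylcyclohex-2-en-1-one, via (1S,2R)-3-methyl-5-(triethylsilylperoxy)cyclohex-3-ene-1,2-diol 2 (not isolated)
Conditions: Co(thd)2 (5 mol %), Et3SiH (1.3 equiv), O2 (1 atm), ClCH2CH2Cl/i-PrOH, 0 °C to rt; then Et3N (1.5 equiv), 0 °C
Reagents that add atoms: dioxygen, O=O
Why: Mukaiyama–Isayama-type cobalt-hydride HAT delivers H• to the unsubstituted diene terminus (future C6), O2 traps the allyl radical at its secondary end so the trisubstituted C2=C3 bond survives, and amine-induced Kornblum–DeLaMare fragmentation of silyl peroxide 2 unveils the C1 ketone without an external oxidant that could touch the two free carbinols, so the bought C4 and C5 stereocentres pass through untouched (the C1 peroxide epimers converge).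

**Step 2**
Reactants: 3 (4R,5S)-4,5-dihydroxy-3-methylcyclohex-2-en-1-one; 4 (2E,6E)-farnesyl bromide
Product: 6 (4R,5S,6S)-4,5-dihydroxy-3-methyl-6-[(2E,6E)-3,7,11-trimethyldodeca-2,6,10-trien-1-yl]cyclohex-2-en-1-one, via trilithium (5R,6S)-4-methylcyclohexa-1,3-diene-2,5,6-triolate 5 (not isolated)
Conditions: LDA (3.3 equiv), THF/DMPU, −78 °C; 4 (1.0 equiv), −78 to −40 °C; AcOH quench, −78 °C
Reagents that add atoms: none
Why: Fráter–Seebach-type alkylation, in which both hydroxyls first become lithium alkoxides (which cannot leave, so E1cB loss and aromatisation are shut off), LDA then removes the kinetic α′-proton of the 3-methylcyclohexenone, and cross-conjugated enolate 5 is C-alkylated by SN2 with the allylic bromide anti to the C5 oxide with the E,E geometry retained (the C6 configuration is provisional and is erased in step 3).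

**Step 3**
Reactants: 6 (4R,5S,6S)-4,5-dihydroxy-3-methyl-6-farnesylcyclohex-2-en-1-one
Product: 8 (1R,5R,6R)-5-hydroxy-4-methyl-1-[(2E,6E)-3,7,11-trimethyldodeca-2,6,10-trien-1-yl]-7-oxabicyclo[4.1.0]hept-3-en-2-one, via (4R,5R,6S)-4,5-dihydroxy-6-iodo-3-methyl-6-farnesylcyclohex-2-en-1-one 7 (not isolated)
Conditions: undivided cell, graphite (+) | Pt (−), NaI (0.3 equiv), Et4NBF4 (0.05 M), MeOH/MeCN 1:3, 0 °C, 5 mA cm⁻², 2.1 F mol⁻¹
Reagents that add atoms: none
Why: Proposed new method: iodide-mediated anodic dehydrogenative oxirane closure of an α-branched β-hydroxy ketone (net loss of H2), in which I⁻ is oxidised to I2 at the anode while MeOH is reduced to H2 and methoxide at the cathode, the methoxide enolises C6–H, the cross-conjugated enolate is iodinated on the face opposite the C4/C5 oxygens to give 7 (a syn-iodide cannot close and is returned to the enolate by halophilic attack of I⁻), and the C5 alkoxide displaces the antiperiplanar tertiary α-keto iodide in a 3-exo-tet SN2 step that forms the C6–O bond, the second ring and the (6R) quaternary centre with the oxygen necessarily cis to the bought C5–O and C4–O bonds; base does not accumulate because it is consumed as fast as it is generated, and the isolated chain alkenes should be spared because enolate iodination is much faster than reversible alkene–I2 complexation; the closest known reaction types are halide-mediated electro-epoxidation of alkenes through halohydrins, iodide-mediated anodic α-functionalisation of ketones, and the ring-closing half of the Darzens reaction, none of which, as far as I know, has been shown on an aromatisation-prone cyclic aldol or for a fully substituted oxirane carbon.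

**Step 4**
Reactants: 8 (1R,5R,6R)-5-hydroxy-4-methyl-1-farnesyl-7-oxabicyclo[4.1.0]hept-3-en-2-one
Product: 9 (4R,5R,6R)-4-acetoxy-5,6-epoxy-3-methyl-6-[(2E,6E)-3,7,11-trimethyldodeca-2,6,10-trien-1-yl]cyclohex-2-en-1-one (target, CID121596208)
Conditions: Ac2O (1.5 equiv), pyridine, DMAP (5 mol %), CH2Cl2, 0 °C
Reagents that add atoms: acetic anhydride, CC(=O)OC(C)=O
Why: Standard DMAP-catalysed O-acylation of the only remaining hydroxyl under weakly basic conditions that leave the epoxy-enone and all three stereocentres untouched.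

**Compound list**
1 | (1S,2R)-3-methylcyclohexa-3,5-diene-1,2-diol | O[C@@H]1C(C)=CC=C[C@@H]1O | starting material
2 | (1S,2R)-3-methyl-5-(triethylsilylperoxy)cyclohex-3-ene-1,2-diol (C5 epimers) | O[C@@H]1C(C)=CC(OO[Si](CC)(CC)CC)C[C@@H]1O | intermediate
3 | (4R,5S)-4,5-dihydroxy-3-methylcyclohex-2-en-1-one | O[C@@H]1C(C)=CC(=O)C[C@@H]1O | intermediate
4 | (2E,6E)-farnesyl bromide | BrC/C=C(\C)CC/C=C(\C)CCC=C(C)C | starting material
5 | trilithium (5R,6S)-4-methylcyclohexa-1,3-diene-2,5,6-triolate | [Li+].[Li+].[Li+].[O-][C@@H]1C(C)=CC([O-])=C[C@@H]1[O-] | intermediate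
6 | (4R,5S,6S)-4,5-dihydroxy-3-methyl-6-[(2E,6E)-farnesyl]cyclohex-2-en-1-one | O[C@@H]1C(C)=CC(=O)[C@@H](C/C=C(\C)CC/C=C(\C)CCC=C(C)C)[C@@H]1O | intermediate
7 | (4R,5R,6S)-4,5-dihydroxy-6-iodo-3-methyl-6-[(2E,6E)-farnesyl]cyclohex-2-en-1-one | O[C@@H]1C(C)=CC(=O)[C@](I)(C/C=C(\C)CC/C=C(\C)CCC=C(C)C)[C@@H]1O | intermediate
8 | (1R,5R,6R)-5-hydroxy-4-methyl-1-[(2E,6E)-farnesyl]-7-oxabicyclo[4.1.0]hept-3-en-2-one | O[C@@H]1C(C)=CC(=O)[C@]2(C/C=C(\C)CC/C=C(\C)CCC=C(C)C)O[C@H]12 | intermediate
9 | (4R,5R,6R)-4-acetoxy-5,6-epoxy-3-methyl-6-[(2E,6E)-farnesyl]cyclohex-2-en-1-one | CC(=O)O[C@@H]1C(C)=CC(=O)[C@]2(C/C=C(\C)CC/C=C(\C)CCC=C(C)C)O[C@H]12 | target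

Total step count: 4. Longest linear sequence: 4 (1 → 3 → 6 → 8 → 9).

**Steps most likely to fail**

Step 3 (the proposed new step).
- Risks: base-induced loss of water from 6 followed by tautomerisation to the farnesyl-toluhydroquinone, retro-aldol epimerisation at C5, dehydroiodination of 7, and iodine attack on the chain alkenes.
- The fallback uses known chemistry, sets out from 6 and comes back at 8.
- TMSOTf/Et3N silylates both hydroxyls and soft-enolises the ketone to (5R,6S)-1-farnesyl-4-methyl-2,5,6-tris(trimethylsilyloxy)cyclohexa-1,3-diene F1.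
- One equivalent of NBS in THF at −78 °C brominates the enol-ether carbon from the face opposite C5–OTMS, giving (4R,5R,6S)-6-bromo-6-farnesyl-3-methyl-4,5-bis(trimethylsilyloxy)cyclohex-2-en-1-one F2.
- K2CO3/MeOH at 0 °C removes the silyl groups, and the C5 alkoxide closes the oxirane as in a halohydrin closure to give 8.

Step 1.
- Risks: O2 capture at the tertiary end of the allyl radical, a second HAT on the remaining alkene, and Lewis-acid-induced dehydration of 1 to cresols.
- The fallback sets out from 1 and comes back at 3.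
- Diimide (potassium azodicarboxylate, AcOH, MeOH) saturates only the disubstituted alkene to give (1S,2R)-3-methylcyclohex-3-ene-1,2-diol F3.
- 2,2-Dimethoxypropane/PPTS gives (3aR,7aS)-2,2,4-trimethyl-3a,6,7,7a-tetrahydro-1,3-benzodioxole F4.
- CrO3·3,5-dimethylpyrazole oxidises the ring allylic CH2 to give (3aR,7aS)-2,2,4-trimethyl-7,7a-dihydro-1,3-benzodioxol-6(3aH)-one F5.
- 80 % aqueous AcOH at 40 °C releases 3.

Step 2.
- Risks: poor solubility of trianion 5, O-alkylation, and proton transfer leading to dialkylation.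
- The fallback sets out from 3 and comes back at 6, and it replaces the polyanion by a neutral palladium-catalysed allylation.
- TESOTf/Et3N gives (5R,6S)-4-methyl-2,5,6-tris(triethylsilyloxy)cyclohexa-1,3-diene F6.
- (2E,6E)-Farnesol with ClCO2Me/pyridine gives (2E,6E)-farnesyl methyl carbonate F7.
- Pd2(dba)3/dppe in THF couples F6 with F7 (Tsuji-type allylation of a silyl enol ether, attack at the unhindered allyl terminus) to give (4R,5S,6S)-6-farnesyl-3-methyl-4,5-bis(triethylsilyloxy)cyclohex-2-en-1-one F8.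
- HF·pyridine then gives 6.

**Further compounds**
F1 | step 3 | (5R,6S)-1-[(2E,6E)-farnesyl]-4-methyl-2,5,6-tris(trimethylsilyloxy)cyclohexa-1,3-diene | C[Si](C)(C)O[C@@H]1C(C)=CC(O[Si](C)(C)C)=C(C/C=C(\C)CC/C=C(\C)CCC=C(C)C)[C@@H]1O[Si](C)(C)C
F2 | step 3 | (4R,5R,6S)-6-bromo-6-[(2E,6E)-farnesyl]-3-methyl-4,5-bis(trimethylsilyloxy)cyclohex-2-en-1-one | C[Si](C)(C)O[C@@H]1C(C)=CC(=O)[C@](Br)(C/C=C(\C)CC/C=C(\C)CCC=C(C)C)[C@@H]1O[Si](C)(C)C
F3 | step 1 | (1S,2R)-3-methylcyclohex-3-ene-1,2-diol | O[C@@H]1C(C)=CCC[C@@H]1O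
F4 | step 1 | (3aR,7aS)-2,2,4-trimethyl-3a,6,7,7a-tetrahydro-1,3-benzodioxole | CC1=CCC[C@@H]2OC(C)(C)O[C@H]12
F5 | step 1 | (3aR,7aS)-2,2,4-trimethyl-7,7a-dihydro-1,3-benzodioxol-6(3aH)-one | CC1=CC(=O)C[C@@H]2OC(C)(C)O[C@H]12
F6 | step 2 | (5R,6S)-4-methyl-2,5,6-tris(triethylsilyloxy)cyclohexa-1,3-diene | CC[Si](CC)(CC)O[C@@H]1C(C)=CC(O[Si](CC)(CC)CC)=C[C@@H]1O[Si](CC)(CC)CC
F7 | step 2 | (2E,6E)-farnesyl methyl carbonate | COC(=O)OC/C=C(\C)CC/C=C(\C)CCC=C(C)C
F8 | step 2 | (4R,5S,6S)-6-[(2E,6E)-farnesyl]-3-methyl-4,5-bis(triethylsilyloxy)cyclohex-2-en-1-one | CC[Si](CC)(CC)O[C@@H]1C(C)=CC(=O)[C@@H](C/C=C(\C)CC/C=C(\C)CCC=C(C)C)[C@@H]1O[Si](CC)(CC)CC
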